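## Structural features

Kweichowenol B (19) is one carbocycle, a cyclohexene (C1–C6, alkene C5=C6), with one exocyclic carbon, C7, on C1; the only other rings are the phenyl groups of two benzoates. Locants used throughout: C1 quaternary carbinol carrying C7, C2 and C3 CHOH, C4 CHOBz. The four stereocentres C1–C4 are contiguous, (1R,2S,3S,4S), and every neighbouring pair of oxygens is trans, so the oxygens on C1 and C3 lie on one face and those on C2 and C4 on the other. Of five oxygens only two are acylated, the primary one on C7 and the allylic secondary one on C4; the tertiary C1–OH and the C2/C3 diol stay free. The compound is fragile towards base (benzoyl migration from C7 to C1 or from C4 to C3) and towards strong acid (ionisation of the tertiary allylic alcohol or the allylic benzoate). The real difficulty is twofold: the alternating facial pattern of four oxygens next to a quaternary centre, and acylating exactly the right two oxygens. The key step exploits the fact that C6–C1(C7)–C2–C3, with oxygen on C3 and unsaturation at C6, is the skeleton of a 3-substituted furan, and C4–C5 with oxygen on C4 is a ketene unit; a [4+2] addition therefore gives the ring as a 7-oxabicyclo[2.2.1]heptene whose oxygen bridges C3 and C6. That bridge later leaves C6 (revealing C5=C6) and stays on C3, and until then it gives the carbocycle an exo and an endo face, which is what lets the C1 oxygen be placed syn and the C2 oxygen anti to it.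

## Logic of the disconnections

19 from 18. Forward, three O–Si bonds (on C1, C2, C3) are cut. The hydroxyls that must stay free are traced back to silyl ethers so that the C4 oxygen is the only one open to acylation; no selection among four hydroxyls is then needed. The demand is cleavage without base, because the free triol lets benzoyl groups migrate.

18 from 17 and 2. The C4 O–acyl bond is cut. The second benzoate comes from the same reagent as the first. The forward step needs a single free hydroxyl and retention at C4.

17 from 16. The C4–H bond is cut (carbinol back to ketone). This removes the C4 stereocentre and exposes an enone. The forward step needs 1,2-selectivity and hydride delivery to the face that leaves O4 trans to O3.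

16 from 13 (through 14 and 15). Retro-β-elimination: the C3 oxygen is reconnected to C6 and a hydrogen returned to C5; forward, the C6–O and one C5–H bond are cut. A C4 carbonyl flanked by a bridgehead can only enolise towards C5, and the only β-leaving group is the bridge, so the alkene and the C3 hydroxyl arise together. Such an opening leaves the surviving oxygen α′ to the carbonyl (a 6-oxy-cyclohex-2-enone), not at the γ-position. The gain is a rigid bicycle with defined faces. The demand is that C1 and C2 are already sp3 and oxygenated, since an alkene there would let the enone tautomerise to a catechol, and that the hydroxyls are masked.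

13 from 10 (through 11 and 12). The C4 carbonyl is traced back to a carbon bearing bromine and a carboxyl group; forward, the C4–CO2H and C4–Br bonds are cut. The carbonyl must be absent while C2 is reduced. The demand is a degradation that needs no base.

10 from 9. The C2–H bond is cut (carbinol back to ketone). All reagents attack the bicycle from the exo face, so an epoxide or diol on C1–C2 would put both oxygens syn to the bridge, whereas O2 must be anti. Opening an exo epoxide at C2 with inversion was rejected for two reasons. An ester on C7 would sooner reach the tertiary C1 through a five-membered acyloxonium ion than C2 through a six-membered one. After bridge opening the epoxide would also be β,γ to the ketone and open to base-induced elimination. A ketone at C2 turns the same exo preference into the required endo hydroxyl. The demand is a non-enolisable C2 ketone (C1 quaternary, C3 bridgehead) and no other reducible carbonyl.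

9 from 8. The C1–O and C2=O bonds are cut back to the C1=C2 alkene. Both oxygens come from one oxidation. The demand is exo attack; regiochemistry is fixed because only C2 carries hydrogen.

8 from 7. One C–O bond of the carboxyl is cut (acid back to aldehyde). The aldehyde is what the cycloaddition delivers and the acid is what the degradation needs.

7 from 3 and 6. The C3–C4 and C5–C6 bonds are cut (retro-[4+2]); the bicycle falls into an aromatic diene and an enal. The gain is the ring, three stereocentres and all seven skeletal carbons in one step. The demand is regio-, exo- and enantiocontrol.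

3 from 1 and 2. The ester C–O bond is cut; the ester is the one the target keeps on C7.

6 from 4 (through 5). The C–Br bond is cut; the demand is clean mono-dehydrobromination.

## Other disconnections considered

Alternative 1: The cut is the C1–C6 bond. An acyclic ketone A2, whose C2–C4 stereocentres are C4–C2 of D-glucose A3 and whose C5=C6 is a (Z)-iodoalkene, would be closed by a Nozaki–Hiyama–Kishi reaction (divalent chromium, nickel co-catalyst). The alkenylchromium would add to the C1 ketone in a 6-exo-trig closure to give the tertiary alcohol A1.
- In favour: three stereocentres are bought with the chiral pool, the Z-iodide fixes the ring alkene, and the organochromium tolerates ethers and does not enolise an α-alkoxy ketone.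
- Against: C1 is the only new centre and its configuration would rest on chelation or Felkin preferences that cannot be guaranteed. Chain elaboration from A3 is long (differentiation of the primary oxygen, oxidation, Z-selective iodo-olefination of an epimerisable α-alkoxy aldehyde). After closure the two p-methoxybenzyl ethers must be exchanged for benzoates and the two benzyl ethers removed without hydrogenating C5=C6. Chromium is used in large excess.
- Comparison: in structure the alternative is linear from one sugar, while the chosen plan joins two small achiral pieces. In mechanism it is a polar organometallic addition against a cycloaddition. It is the better plan for security of the C2–C4 and absolute configuration and has no regiochemical question. It is equal in needing protecting groups. It is worse in step count, roughly twice that of the chosen plan.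

Alternative 2: The cut is the C1–O and C2–O bonds. Whole cells carrying a benzoate dioxygenase would oxidise benzoic acid A5 at the ipso and ortho carbons to the diene diol acid A4.
- In favour: one step from an achiral aromatic would give enantiopure material with the quaternary C1 in the absolute configuration of 19. The carboxyl becomes C7 and the diene supplies C5=C6 and a handle for C3 and C4.
- Against: in A4 the C1 and C2 hydroxyls are cis, whereas 19 needs them trans, so C2 must be inverted at a secondary carbinol beside a quaternary centre. The diene aromatises by loss of water and dimerises. C3=C4 must be dioxygenated trans with O3 syn to O1 while C5=C6 is spared. A mutant strain and fermentation are required.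
- Comparison: in structure both plans take every ring carbon from one small precursor set (equal). In stereocontrol the enzymatic step would be better than a catalytic cycloaddition that is unproven on a substituted furan. Both plans must correct C2 (equal), though the chosen plan does it on a rigid bicycle with predictable facial bias. In step count the alternative would be equal or slightly better (about eight to ten). The chosen plan needs only ordinary bench chemistry.

Alternative 3: The cut is the C2–O and C3–O bonds of an epoxide. The achiral quinol A7 would be epoxidised with a chiral primary-amine salt and a peroxide (iminium activation, conjugate addition of hydroperoxide, closure onto O–O) at one enantiotopic alkene, syn to the hydroxyl, to give the epoxy ketone A6.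
- In favour: it is the shortest plan, and one catalytic step sets C1, C2 and C3. In A6 the epoxide lies on C2–C3 and C1 bears a free hydroxyl, so the C7 benzoate can reach only C2, through a six-membered acyloxonium ion and with inversion. This gives the trans C1/C2 and C2/C3 relationships directly, without the competing five-membered participation that an epoxide on C1–C2 would suffer.
- Against: the catalyst must choose both the alkene and the face. Iminium formation on a cross-conjugated dienone with a γ-quaternary centre is demanding. Double epoxidation and the base sensitivity of an α,β-epoxy ketone are risks. After opening, the C4 reduction would face competing direction by the C2 and C3 hydroxyls, and the last benzoylation must pick C4–OH out of three secondary hydroxyls.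
- Comparison: in step economy the alternative is clearly better (about six or seven steps against eleven). Its construction of the C1/C2 trans diol is more direct (better). Enantiocontrol rests in both plans on a catalytic step untested on the exact substrate (equal). The end-game is cleaner in the chosen plan, where C1–C3 are silylated when C4 is reduced and acylated.

Key step: step 3

Assumption: the oxazaborolidinone from N-tosyl-(R)-tryptophan is taken to shield 2-bromoacrolein in the sense that leads to the (3S,4S,6S) adduct 7, by analogy with the behaviour of its enantiomer towards cyclopentadiene; if the sense is the opposite, the (S)-tryptophan catalyst is used.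

Remark: in 7 the formyl group is exo and the bridge oxygen lies on the face that C3 needs in 19; the C4 centre of 7 is erased in step 7.

## Route

Step 1
Reactants: 1 3-furanmethanol; 2 benzoyl chloride
Product: 3 furan-3-ylmethyl benzoate
Conditions: BzCl, Et3N, DMAP (cat.), CH2Cl2, 0 °C to rt
Reagents that add atoms: benzoyl chloride (2), O=C(Cl)c1ccccc1
Why: Nucleophilic acyl substitution at the acid chloride with DMAP as acyl-transfer catalyst; the benzoate is the group that 19 keeps on C7.

Step 2
Reactants: 4 acrolein
Product: 6 2-bromoacrolein, via 2,3-dibromopropanal 5 (not isolated)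
Conditions: Br2, CH2Cl2, −78 °C; then Et3N, −78 to 0 °C
Reagents that add atoms: bromine, BrBr
Why: Ionic anti-addition of bromine to the alkene gives 5; triethylamine then removes the acidic α-hydrogen and the β-bromide leaves (E1cB-type dehydrobromination), giving the α-bromo enal.

Step 3
Reactants: 3 furan-3-ylmethyl benzoate; 6 2-bromoacrolein
Product: 7 [(1S,4S,5S)-5-bromo-5-formyl-7-oxabicyclo[2.2.1]hept-2-en-2-yl]methyl benzoate (formyl exo, bromine endo; 3S,4S,6S in route numbering)
Conditions: (4R)-2-butyl-4-(1H-indol-3-ylmethyl)-3-(4-methylphenylsulfonyl)-1,3,2-oxazaborolidin-5-one (10 mol%), CH2Cl2, −78 °C, cold quench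
Reagents that add atoms: none
Why: The boron Lewis acid binds the formyl oxygen of 6 in its s-cis form, the indole of the catalyst stacks on the bound enal and leaves one face open, and 3 adds through its 2- and 5-positions in a concerted, asynchronous, suprafacial [4π+2π] cycloaddition in which the bond from the enal CH2 (C5) to the furan carbon next to the substituent (C6) is the more advanced. The closest known reaction is the oxazaborolidinone-catalysed Diels–Alder addition of furan itself to 2-haloacroleins. The carbocycle is closed by this intermolecular cycloaddition (bonds C3–C4 and C5–C6), and the furan oxygen becomes the one-atom bridge of the 7-oxabicyclo[2.2.1]heptene. The bridgehead centres C3 and C6 are cis by the suprafacial addition and their absolute sense follows from the catalyst-controlled face of the dienophile; C4 is set by the exo preference of the formyl group of an α-bromo enal (bromine endo) and is erased in step 7. Three selectivities are needed: regiochemistry, for which the 3-substituent makes the adjacent furan α-carbon the more nucleophilic terminus (attack there places the developing positive charge on the substituted carbon); exo/endo selectivity, which is intrinsic to 6; and enantioselectivity, which comes from the catalyst. The reaction is run at −78 °C and quenched cold because furan adducts revert easily, and 7 is oxidised at once.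

Step 4
Reactants: 7 bromoaldehyde adduct
Product: 8 (1S,2S,4S)-5-(benzoyloxymethyl)-2-bromo-7-oxabicyclo[2.2.1]hept-5-ene-2-carboxylic acid (carboxyl exo)
Conditions: NaClO2, NaH2PO4, 2-methyl-2-butene, t-BuOH/THF/H2O, 0 °C
Reagents that add atoms: sodium chlorite, [Na+].[O-]Cl=O
Why: Pinnick oxidation of a non-enolisable aldehyde through its chlorous acid adduct; 2-methyl-2-butene removes HOCl before it can add to the strained alkene, and the cold, near-neutral medium limits cycloreversion. No stereocentre is changed.

Step 5
Reactants: 8 bromo acid
Product: 9 (1S,2S,4S,5S)-5-(benzoyloxymethyl)-2-bromo-5-hydroxy-6-oxo-7-oxabicyclo[2.2.1]heptane-2-carboxylic acid (5-OH exo; route numbering C1–OH, C2=O)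
Conditions: RuCl3 (1 mol%), KHSO5 (as 2KHSO5·KHSO4·K2SO4), NaHCO3, EtOAc/MeCN/H2O, 0 °C to rt
Reagents that add atoms: potassium peroxymonosulfate, [K+].[O-]S(=O)(=O)OO
Why: RuO4 formed in situ adds [3+2] to the exo face of the strained trisubstituted alkene (the face of the oxygen bridge; the endo face is screened by the bromine on C4), and the ruthenate ester is oxidised on to the α-hydroxy ketone (ketohydroxylation of an alkene). Regiochemistry is automatic because only C2 carries hydrogen: C1 becomes the tertiary carbinol with its hydroxyl exo, syn to the bridge oxygen on C3, and C2 the ketone.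

Step 6
Reactants: 9 α-hydroxy ketone acid
Product: 10 (1S,2S,4S,5R,6S)-5-(benzoyloxymethyl)-2-bromo-5,6-dihydroxy-7-oxabicyclo[2.2.1]heptane-2-carboxylic acid (5-OH exo, 6-OH endo; route numbering C1–OH exo, C2–OH endo)
Conditions: NaBH4, THF/MeOH, −20 °C; aq. NaH2PO4 work-up
Reagents that add atoms: none
Why: Borohydride reduction of the strained, non-enolisable C2 ketone; hydride enters from the exo face because the endo face is blocked by the endo bromine on C4 and the CH2OBz group on C1, so the new hydroxyl is endo, trans to the oxygens on C1 and C3. The carboxylate, the tertiary bromide and the benzoate are not reduced under these conditions.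

Step 7
Reactants: 10 diol bromo acid
Product: 13 [(1S,2R,3S,4S)-2,3-dihydroxy-5-oxo-7-oxabicyclo[2.2.1]heptan-2-yl]methyl benzoate (route numbering C1–OH exo, C2–OH endo, C4=O), via acyl azide 11 (not isolated), via bromo isocyanate 12 (not isolated)
Conditions: (PhO)2P(O)N3, Et3N, 1,4-dioxane, rt; then AcOH/H2O, 65 °C
Reagents that add atoms: water, O
Why: Curtius rearrangement of the α-bromo acyl azide 11 (migration with retention) gives the α-bromo isocyanate 12, which water converts through the carbamic acid, with loss of CO2, bromide and ammonia, into the ketone; this is the classical unveiling of a 2-haloacrylic ketene equivalent. Water in large excess and a weakly acidic medium keep the isocyanate from being captured by the hydroxyls and the β-hydroxy ketone 13 from retro-aldol cleavage; the C4 stereocentre disappears.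

Step 8
Reactants: 13 diol ketone
Product: 16 [(1R,2S,3S)-4-oxo-1,2,3-tris(triethylsilyloxy)cyclohex-5-en-1-yl]methyl benzoate, via bis-silyl ketone 14 (not isolated), via silyl enol ether 15 (not isolated)
Conditions: Et3SiOTf (5 equiv), Et3N (8 equiv), CH2Cl2, −78 °C to rt
Reagents that add atoms: triethylsilyl trifluoromethanesulfonate, CC[Si](CC)(CC)OS(=O)(=O)C(F)(F)F
Why: The silyl triflate silylates both hydroxyls (14) and, with the amine, converts the ketone into its silyl enol ether towards C5 (15), the only direction open because C3 is a bridgehead; silyl triflate on the bridge oxygen then triggers β-elimination of the C6–O bond, the silyl triflate/amine opening known for 7-oxabicyclo[2.2.1]heptan-2-ones. The product is the C5=C6 enone with the former bridge oxygen kept on C3 as its silyl ether; no stereocentre is touched.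

Step 9
Reactants: 16 tris(silyl) enone
Product: 17 [(1R,2S,3R,4S)-4-hydroxy-1,2,3-tris(triethylsilyloxy)cyclohex-5-en-1-yl]methyl benzoate (C4–OH trans to the C3 oxygen)
Conditions: NaBH4, CeCl3·7H2O, MeOH, −78 °C
Reagents that add atoms: none
Why: Luche 1,2-reduction of the enone; in the half-chair that keeps the three silyloxy groups pseudo-equatorial, hydride should add axially to C4, antiperiplanar to the axial C3–H and on the face of the C3 oxygen, which gives the pseudo-equatorial C4 hydroxyl trans to that oxygen. Cerium suppresses conjugate reduction.

Step 10
Reactants: 17 allylic alcohol; 2 benzoyl chloride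
Product: 18 [(1R,2S,3R,4S)-4-(benzoyloxy)-1,2,3-tris(triethylsilyloxy)cyclohex-5-en-1-yl]methyl benzoate
Conditions: BzCl, pyridine, DMAP (cat.), CH2Cl2, 0 °C to rt
Reagents that add atoms: benzoyl chloride (2), O=C(Cl)c1ccccc1
Why: DMAP-catalysed acylation of the only free hydroxyl; configuration at C4 is retained and no selection among hydroxyls is needed because C1, C2 and C3 are silylated.

Step 11
Reactants: 18 tris(silyl) dibenzoate
Product: 19 Kweichowenol B, [(1R,2S,3S,4S)-4-(benzoyloxy)-1,2,3-trihydroxycyclohex-5-en-1-yl]methyl benzoate
Conditions: HF·pyridine, pyridine, THF, 0 °C to rt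
Reagents that add atoms: none
Why: Fluoride-assisted cleavage of the three Si–O bonds in a buffered acidic medium, which avoids the base-induced benzoyl migrations (C7 to C1, C4 to C3) open to the free triol; no stereocentre is involved.

## Compound list

1 | 3-furanmethanol | OCc1ccoc1 | starting material
2 | benzoyl chloride | O=C(Cl)c1ccccc1 | starting material
3 | furan-3-ylmethyl benzoate | O=C(OCc1ccoc1)c1ccccc1 | intermediate
4 | acrolein | C=CC=O | starting material
5 | 2,3-dibromopropanal (racemic) | O=CC(Br)CBr | intermediate (not isolated)
6 | 2-bromoacrolein | C=C(Br)C=O | intermediate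
7 | [(1S,4S,5S)-5-bromo-5-formyl-7-oxabicyclo[2.2.1]hept-2-en-2-yl]methyl benzoate, formyl exo | O=C(OCC1=C[C@@H]2O[C@H]1C[C@@]2(Br)C=O)c1ccccc1 | intermediate
8 | (1S,2S,4S)-5-(benzoyloxymethyl)-2-bromo-7-oxabicyclo[2.2.1]hept-5-ene-2-carboxylic acid | O=C(OCC1=C[C@@H]2O[C@H]1C[C@@]2(Br)C(=O)O)c1ccccc1 | intermediate
9 | (1S,2S,4S,5S)-5-(benzoyloxymethyl)-2-bromo-5-hydroxy-6-oxo-7-oxabicyclo[2.2.1]heptane-2-carboxylic acid | O=C(OC[C@@]1(O)C(=O)[C@@H]2O[C@H]1C[C@@]2(Br)C(=O)O)c1ccccc1 | intermediate
10 | (1S,2S,4S,5R,6S)-5-(benzoyloxymethyl)-2-bromo-5,6-dihydroxy-7-oxabicyclo[2.2.1]heptane-2-carboxylic acid | O=C(OC[C@@]1(O)[C@@H](O)[C@@H]2O[C@H]1C[C@@]2(Br)C(=O)O)c1ccccc1 | intermediate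
11 | acyl azide of 10 (same configuration) | O=C(OC[C@@]1(O)[C@@H](O)[C@@H]2O[C@H]1C[C@@]2(Br)C(=O)N=[N+]=[N-])c1ccccc1 | intermediate (not isolated)
12 | α-bromo isocyanate from 11 (C4: bromine endo, isocyanate exo) | O=C(OC[C@@]1(O)[C@@H](O)[C@@H]2O[C@H]1C[C@@]2(Br)N=C=O)c1ccccc1 | intermediate (not isolated)
13 | [(1S,2R,3S,4S)-2,3-dihydroxy-5-oxo-7-oxabicyclo[2.2.1]heptan-2-yl]methyl benzoate | O=C(OC[C@@]1(O)[C@@H](O)[C@@H]2O[C@H]1CC2=O)c1ccccc1 | intermediate
14 | [(1S,2S,3S,4S)-5-oxo-2,3-bis(triethylsilyloxy)-7-oxabicyclo[2.2.1]heptan-2-yl]methyl benzoate | O=C(OC[C@@]1(O[Si](CC)(CC)CC)[C@@H](O[Si](CC)(CC)CC)[C@@H]2O[C@H]1CC2=O)c1ccccc1 | intermediate (not isolated)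
15 | [(1S,2S,3S,4S)-2,3,5-tris(triethylsilyloxy)-7-oxabicyclo[2.2.1]hept-5-en-2-yl]methyl benzoate | O=C(OC[C@@]1(O[Si](CC)(CC)CC)[C@@H](O[Si](CC)(CC)CC)[C@@H]2O[C@H]1C=C2O[Si](CC)(CC)CC)c1ccccc1 | intermediate (not isolated)
16 | [(1R,2S,3S)-4-oxo-1,2,3-tris(triethylsilyloxy)cyclohex-5-en-1-yl]methyl benzoate | O=C(OC[C@]1(O[Si](CC)(CC)CC)C=CC(=O)[C@@H](O[Si](CC)(CC)CC)[C@@H]1O[Si](CC)(CC)CC)c1ccccc1 | intermediate
17 | [(1R,2S,3R,4S)-4-hydroxy-1,2,3-tris(triethylsilyloxy)cyclohex-5-en-1-yl]methyl benzoate | O=C(OC[C@]1(O[Si](CC)(CC)CC)C=C[C@H](O)[C@@H](O[Si](CC)(CC)CC)[C@@H]1O[Si](CC)(CC)CC)c1ccccc1 | intermediate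
18 | [(1R,2S,3R,4S)-4-(benzoyloxy)-1,2,3-tris(triethylsilyloxy)cyclohex-5-en-1-yl]methyl benzoate | O=C(OC[C@]1(O[Si](CC)(CC)CC)C=C[C@H](OC(=O)c2ccccc2)[C@@H](O[Si](CC)(CC)CC)[C@@H]1O[Si](CC)(CC)CC)c1ccccc1 | intermediate
19 | Kweichowenol B, [(1R,2S,3S,4S)-4-(benzoyloxy)-1,2,3-trihydroxycyclohex-5-en-1-yl]methyl benzoate | O=C(OC[C@]1(O)C=C[C@H](OC(=O)c2ccccc2)[C@@H](O)[C@@H]1O)c1ccccc1 | target

## Step count and least certain steps

Total step count: 11. Longest linear sequence: 10 steps (steps 1 and 3–11, from 1); step 2 is a one-step side branch.

Step 3 (key step). Most likely to go wrong: insufficient regiocontrol, because a CH2OBz group is only a weak director and the hindered furan carbon must form the leading bond. Also possible are erosion of enantioselectivity if the ester carbonyl competes for boron, and cycloreversion on warming. Fallback (sets out from 3 and 6, returns at 8): the cycloaddition is run without asymmetric induction (BF3·OEt2, CH2Cl2, −78 °C) to give the racemic bromoaldehyde F1. Pinnick oxidation as in step 4 gives the racemic bromo acid F2. Crystallisation with the 1-phenylethylamine enantiomer whose salt with 8 is the less soluble one gives the diastereomerically pure ammonium salt F3, which on acidification returns 8. The crystallisations also remove the regioisomeric acid.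

Step 5. Most likely to go wrong: over-oxidation with C1–C2 cleavage of the α-hydroxy ketone, or solvolysis of the tertiary α-bromo carboxylate in the aqueous bicarbonate. Fallback (from 8, back at 9): OsO4 (cat.) with N-methylmorpholine N-oxide dihydroxylates the alkene from the exo face to the exo,exo-diol acid F4. Dess–Martin periodinane then oxidises the secondary C2 hydroxyl, the tertiary one being inert, to 9.

Step 7. Most likely to go wrong: capture of the isocyanate by the hydroxyl groups, giving urethanes, or retro-aldol opening of the β-hydroxy ketone if the medium turns basic. Fallback (from 10, back at 14): both hydroxyls are silylated first (Et3SiOTf, 2,6-lutidine; the silyl ester is hydrolysed on work-up) to the bis(triethylsilyl) ether acid F5. Its Curtius degradation under the conditions of step 7 gives 14, which then needs only enolisation and opening under the conditions of step 8.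

Step 8. Most likely to go wrong: incomplete silylation of the hindered tertiary hydroxyl, or further enolisation of the product towards C3 followed by loss of the C2 oxygen or epimerisation at C3. Fallback (from 13, back at 16): 13 is silylated at −78 °C with Et3SiOTf and 2,6-lutidine and 14 is isolated. Kinetic deprotonation of 14 with LiN(SiMe3)2 in THF at −78 °C gives the enolate towards C5, which expels the bridge oxygen (E1cB). An acetic acid quench at −78 °C gives the hydroxy enone F6, and silylation of its C3 hydroxyl (Et3SiOTf, 2,6-lutidine) gives 16.

Step 9. Most likely to go wrong: poor facial selectivity, or hydride attack from the face opposite to the C3 oxygen if the ring prefers another conformation. Fallback (from 16, back at 18): hydride attack from the other face gives the cis-alcohol F7. F7 is then esterified under Mitsunobu conditions (PPh3, diethyl azodicarboxylate, benzoic acid), which inverts C4 and installs the benzoate in one operation. This gives 18 and bypasses step 10.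

## Further compounds

F1 | step 3 | racemic bromoaldehyde (7 and its enantiomer, 1:1) | O=C(OCC1=C[C@@H]2O[C@H]1C[C@@]2(Br)C=O)c1ccccc1.O=C(OCC1=C[C@H]2O[C@@H]1C[C@]2(Br)C=O)c1ccccc1
F2 | step 3 | racemic bromo acid (8 and its enantiomer, 1:1) | O=C(OCC1=C[C@@H]2O[C@H]1C[C@@]2(Br)C(=O)O)c1ccccc1.O=C(OCC1=C[C@H]2O[C@@H]1C[C@]2(Br)C(=O)O)c1ccccc1
F3 | step 3 | 1-phenylethylammonium salt of 8 (hand of the amine not drawn) | O=C(OCC1=C[C@@H]2O[C@H]1C[C@@]2(Br)C(=O)[O-])c1ccccc1.CC([NH3+])c1ccccc1
F4 | step 5 | exo,exo-diol acid, (1S,2S,4S,5R,6R)-5-(benzoyloxymethyl)-2-bromo-5,6-dihydroxy-7-oxabicyclo[2.2.1]heptane-2-carboxylic acid | O=C(OC[C@@]1(O)[C@H](O)[C@@H]2O[C@H]1C[C@@]2(Br)C(=O)O)c1ccccc1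
F5 | step 7 | bis(triethylsilyl) ether of 10 (C1–O exo, C2–O endo silylated, free acid) | O=C(OC[C@@]1(O[Si](CC)(CC)CC)[C@@H](O[Si](CC)(CC)CC)[C@@H]2O[C@H]1C[C@@]2(Br)C(=O)O)c1ccccc1
F6 | step 8 | [(1R,2S,3S)-3-hydroxy-4-oxo-1,2-bis(triethylsilyloxy)cyclohex-5-en-1-yl]methyl benzoate | O=C(OC[C@]1(O[Si](CC)(CC)CC)C=CC(=O)[C@@H](O)[C@@H]1O[Si](CC)(CC)CC)c1ccccc1
F7 | step 9 | [(1R,2S,3R,4R)-4-hydroxy-1,2,3-tris(triethylsilyloxy)cyclohex-5-en-1-yl]methyl benzoate (C4 epimer of 17) | O=C(OC[C@]1(O[Si](CC)(CC)CC)C=C[C@@H](O)[C@@H](O[Si](CC)(CC)CC)[C@@H]1O[Si](CC)(CC)CC)c1ccccc1
A1 | alternative 1 | protected 1-C-(hydroxymethyl)cyclohex-5-ene-1,2,3,4-tetrol with free C1 hydroxyl | COc1ccc(COC[C@]2(O)C=C[C@H](OCc3ccc(OC)cc3)[C@@H](OCc3ccccc3)[C@@H]2OCc4ccccc4)cc1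
A2 | alternative 1 | acyclic (Z)-iodoalkenyl ketone, open-chain precursor of A1 | COc1ccc(COCC(=O)[C@@H](OCc2ccccc2)[C@H](OCc2ccccc2)[C@@H](OCc2ccc(OC)cc2)/C=C\I)cc1
A3 | alternative 1 | D-glucose | OC[C@H]1OC(O)[C@H](O)[C@@H](O)[C@@H]1O
A4 | alternative 2 | (1S,2R)-1,2-dihydroxycyclohexa-3,5-diene-1-carboxylic acid | OC(=O)[C@]1(O)C=CC=C[C@H]1O
A5 | alternative 2 | benzoic acid | O=C(O)c1ccccc1
A6 | alternative 3 | 2,3-epoxy-4-oxo quinol benzoate, epoxide syn to the C1 hydroxyl | O=C(OC[C@]1(O)C=CC(=O)[C@H]2O[C@@H]12)c1ccccc1
A7 | alternative 3 | (1-hydroxy-4-oxocyclohexa-2,5-dien-1-yl)methyl benzoate | O=C1C=CC(O)(COC(=O)c2ccccc2)C=C1
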